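The blue run, the faster of the two earlier runs, loses 0.0975 decades of electrophile by its first reading. A decade here is the common logarithm of charged over remaining electrophile, so paces in decades per minute add up along a run.

| setting | amber | blue | theta | zeta | beta |
|---|---|---|---|---|---|
| electrophile | 0.30 M | 0.30 M | 0.30 M | 0.30 M | 0.30 M |
| nucleophile | 0.53 M | 2.4 M | 0.450 M | 0.900 M | 1.80 M |
| gas | 37 mM (held) | 37 mM (held) | 37 mM (held) | 37 mM (held) | 37 mM (held) |
| remark | run made earlier | run made earlier |  |  |  |
| time |  |  | 2.5 h | 2.5 h | 2.5 h |

| run | time / min | electrophile / % | target / % |
|---|---|---|---|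
| amber | 20.0 | 84.4 | 14.4 |
| amber | 40.0 | 74.1 | 22.4 |
| amber | 60.0 | 67.5 | 26.1 |
| amber | 80.0 | 62.7 | 28.5 |
| blue | 6.00 | 79.9 | 21.0 |
| blue | 15.0 | 60.5 | 39.7 |
| blue | 30.0 | 41.9 | 50.4 |
| blue | 80.0 | 21.3 | 57.2 |

(each reading ± 1 percentage point)

- at the start none of the gas is in solution

* part of the electrophile that has reacted at the end, theta
* part of the electrophile that has reacted at the end, zeta
* part of the electrophile that has reacted at the end, beta
* what raising the concentration of nucleophile from its lowest to its highest value here does to the part of the electrophile that has reacted (changes below 5 percentage points count as none) (it falls / no change / it rises)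

Divided by c(nucleophile), blue's start pace reads 0.00677 M⁻¹ min⁻¹, and amber's first reading gives 0.00695 M⁻¹ min⁻¹, about the same, so these two first readings fit a start pace proportional to c(nucleophile).

Neither run keeps that pace. Amber's pace over its last interval is lower than over its first by a factor of 2.30, and blue's, from its third reading to its last, by 2.76, a greater factor. Amber stands at 56.5 min after 80.0 min, and this is its effective time, the minutes at the start pace that give the decades reached. Blue stands at 41.4 min after the same time.

On logarithmic axes, effective time grows with clock time to the power 0.613, the mean of the two runs, and goes with c(nucleophile) to the power −0.207. Carried from amber to 2.5 h, this gives 85.9 min for theta, 74.5 min for zeta and 64.5 min for beta. With the start pace, this reckoning of my own yields conversions of 45.3%, 64.8% and 83.6%.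

The forecast, which reckons with “a limited effective time”, gives 41%, 62% and 82%, each lower than the reckoning here, and says of raising the nucleophile: it rises.

The flask reaches 43.2% in theta, 64.4% in zeta and 82.4% in beta; from theta to beta it rises, by 39 percentage points.

    2 nucleophile → self-condensation product (k = 1.12 × 10⁻⁴ M⁻¹ s⁻¹)
    nucleophile + acid set free ⇌ protonated nucleophile, settled at all times (K = 10900 M⁻¹)
    target ⇌ isomer of the product (K = 2.38, k = 1.11 × 10⁻⁴ s⁻¹)
    electrophile + nucleophile → acid set free + target (k = 3.11 × 10⁻⁴ M⁻¹ s⁻¹)
    acid set free + free base ⇌ salt of the base, settled at all times (K = 65.7 M⁻¹)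
    gas ⇌ free base, rate k6*(csat - [free base]) (kL = 3.64 × 10⁻⁴ s⁻¹)

In beta, self-condensation used nucleophile 4.3 times as fast as the step to target just after the start. Of its turnover up to the end, the step to target had 86% behind it by 1.25 h, while the step from target to its isomer had 15% of its own behind it by 0.500 h, and 15.5% of the charged nucleophile stood free at the end. Beta's conversion corresponds to an effective time of 61.9 min; the neighbour flask, the same as beta but with 0.75 M of electrophile, reaches 69.8% on 42.7 min.

Readings and results stem from a simulated flask with made-up constants.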